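The C9–C11 bond (labdane numbering) is made by α′-alkylation of the cross-conjugated lithium dienolate of a cis-fused Δ6-8-oxo-decalin with the complete, enantiopure C11–C15 iodo ester. The step exploits C9 as the only enolisable CH2 between the C8 carbonyl and quaternary C10 in ring B, and the folded cis A/B fusion, whose convex face places the chain syn to the C10 methyl. In one operation it joins both halves and sets C9. The enone precursor comes from a catalytic asymmetric conjugate addition (sets C10) and a vinylogous cationic ring closure (sets C5); the C8 ketone is later converted into the tertiary acetate.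

Key step: step 7

Assumption: the SMILES is taken as written, i.e. the A/B-cis (5β-H) isomer, (5R,8R,9R,10S,13S) in labdane numbering; it is not the trans-fused natural labdanolic acid series, so the decalin is built de novo.
Assumption: (R)-methyl hydrogen 3-methylglutarate, 5-bromo-2-methylpent-2-ene and both enantiomers of the chiral NHC precursor are treated as purchasable.

Step 1
Reactants: 1 3-methylcyclohex-2-en-1-one; 2 5-bromo-2-methylpent-2-ene
Product: 4 (R)-3-methyl-3-(4-methylpent-3-en-1-yl)cyclohexan-1-one, via homoprenylmagnesium bromide 3 (not isolated)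
Conditions: 2, Mg, Et2O; then Cu(OTf)2 (3 mol %), chiral C2-symmetric imidazolinium NHC precursor (4 mol %), 1, Et2O, 0 °C; aq. NH4Cl
Reagents that add atoms: none
Why: Copper/NHC-catalysed asymmetric conjugate addition of a Grignard reagent to a β-substituted cyclohexenone; the quaternary centre (later C10) is set by the catalyst, whose enantiomer is chosen to give the R ketone.

Step 2
Reactants: 4 (R)-3-methyl-3-(4-methylpent-3-en-1-yl)cyclohexan-1-one
Product: 5 (S)-5-methyl-5-(4-methylpent-3-en-1-yl)cyclohex-2-en-1-one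
Conditions: IBX (2 equiv), DMSO/toluene, 70 °C
Reagents that add atoms: none
Why: IBX α,β-dehydrogenation of a ketone; the quaternary carbon carries no β-hydrogen, so only the C5–C6 side of the ketone can be desaturated, and the stereocentre is untouched (descriptor changes by CIP rules only).

Step 3
Reactants: 5 (S)-5-methyl-5-(4-methylpent-3-en-1-yl)cyclohex-2-en-1-one
Product: 6 (S)-5-(4-chloro-4-methylpentyl)-5-methylcyclohex-2-en-1-one
Conditions: HCl (4 M in dioxane), CH2Cl2, 0 °C; aq. NaHCO3
Reagents that add atoms: hydrogen chloride, Cl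
Why: Markovnikov hydrochlorination of the trisubstituted alkene gives the tertiary chloride as a selective cation precursor; β-addition of HCl to the enone is reversible and is undone on work-up.

Step 4
Reactants: 6 (S)-5-(4-chloro-4-methylpentyl)-5-methylcyclohex-2-en-1-one
Product: 8 (4aR,8aR)-5,5,8a-trimethyl-4a,5,6,7,8,8a-hexahydronaphthalen-2(1H)-one, via silyl dienol ether 7 (not isolated)
Conditions: TBSOTf, Et3N, CH2Cl2, 0 °C→rt; then ZnCl2 (20 mol %), CH2Cl2, −20 °C→rt
Reagents that add atoms: none
Why: Thermodynamic silylation should give the linear 1-silyloxy-1,3-diene, whose γ-carbon captures the Lewis-acid-ionised tertiary chloride (intramolecular, vinylogous Reetz-type SN1 alkylation of a silyl enol ether); the new bond at C4a must form perpendicular to the diene while the tether sits on the adjacent quaternary C8a, so only the cis-fused ring (H-4a cis to the angular methyl) can close.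

Step 5
Reactants: 9 (R)-5-methoxy-3-methyl-5-oxopentanoic acid
Product: 11 (S)-4-methyltetrahydro-2H-pyran-2-one, via hydroxy acid 10 (not isolated)
Conditions: LiBH4, THF, 0 °C→reflux; then 2 M HCl, rt
Reagents that add atoms: none
Why: LiBH4 reduces the ester while the lithium carboxylate is inert, and acidification lactonises the hydroxy acid; the stereocentre is not involved.

Step 6
Reactants: 11 (S)-4-methyltetrahydro-2H-pyran-2-one
Product: 13 methyl (R)-5-iodo-3-methylpentanoate, via silyl iodo ester 12 (not isolated)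
Conditions: TMSI, CH2Cl2, rt; then MeOH, rt
Reagents that add atoms: iodotrimethylsilane, C[Si](C)(C)I; methanol, CO
Why: Iodide opens the silyl-activated lactone by SN2 attack at the primary O–CH2 carbon, and methanolysis of the silyl ester under the acidic conditions gives the methyl ester (lactone-to-iodo-ester conversion); the stereocentre is not involved.

Step 7
Reactants: 8 (4aR,8aR)-5,5,8a-trimethyl-4a,5,6,7,8,8a-hexahydronaphthalen-2(1H)-one; 13 methyl (R)-5-iodo-3-methylpentanoate
Product: 15 methyl (3S)-3-methyl-5-[(1R,4aR,8aS)-5,5,8a-trimethyl-2-oxo-1,2,4a,5,6,7,8,8a-octahydronaphthalen-1-yl]pentanoate, via lithium dienolate 14 (not isolated)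
Conditions: LDA (1.05 equiv), THF, −78 °C; then 13, DMPU, −78→−20 °C; aq. NH4Cl
Reagents that add atoms: none
Why: LDA removes a proton from C1, the only accessible α′-CH2 of enone 8 (the γ-H at C4a is tertiary and buried), to give the cross-conjugated lithium dienolate 14, which is C-alkylated by the primary iodide in an SN2 reaction. The closest known reaction type is the kinetic α′-alkylation of cyclohexenone enolates. No ring is closed. The new stereocentre C1 (labdane C9) is controlled by the cis ring fusion: the electrophile bonds perpendicular to the dienolate on the convex face, anti to the pseudo-axial C8a–C8 ring bond, because the other face is syn-axial to the quaternary C5 carbon, so the chain ends cis to the angular methyl. The step needs C- over O-alkylation and mono-alkylation; the lithium counter-ion, the soft iodide and the hindered remaining α′-H should secure this. The ester and the C3 stereocentre of 13 should survive because enolate formation is complete before 13 is added.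

Step 8
Reactants: 15 methyl (3S)-3-methyl-5-[(1R,4aR,8aS)-5,5,8a-trimethyl-2-oxo-1,2,4a,5,6,7,8,8a-octahydronaphthalen-1-yl]pentanoate
Product: 16 methyl (3S)-3-methyl-5-[(1R,4aR,8aS)-5,5,8a-trimethyl-2-oxodecahydronaphthalen-1-yl]pentanoate
Conditions: H2 (1 atm), 10% Pd/C, EtOAc, rt
Reagents that add atoms: none
Why: Catalytic hydrogenation of the disubstituted enone C=C under neutral conditions; no stereocentre is formed and the epimerisable C1 centre is not exposed to base.

Step 9
Reactants: 16 methyl (3S)-3-methyl-5-[(1R,4aR,8aS)-5,5,8a-trimethyl-2-oxodecahydronaphthalen-1-yl]pentanoate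
Product: 17 methyl (3S)-3-methyl-5-[(1S,4aR,8aS)-5,5,8a-trimethyl-2-methylidenedecahydronaphthalen-1-yl]pentanoate
Conditions: Zn, CH2Br2, TiCl4, THF/CH2Cl2, 0 °C→rt
Reagents that add atoms: dibromomethane, BrCBr
Why: Takai–Lombardo methylenation uses a non-basic gem-dimetallic reagent that methylenates hindered, enolisable ketones without epimerising the α-centre and leaves the methyl ester alone (the C1 descriptor changes by CIP rules only).

Step 10
Reactants: 17 methyl (3S)-3-methyl-5-[(1S,4aR,8aS)-5,5,8a-trimethyl-2-methylidenedecahydronaphthalen-1-yl]pentanoate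
Product: 19 methyl (3S)-5-[(1R,2R,4aR,8aS)-2-hydroxy-2,5,5,8a-tetramethyldecahydronaphthalen-1-yl]-3-methylpentanoate, via organomercurial 18 (not isolated)
Conditions: Hg(OAc)2, THF/H2O, rt; then NaBH4, 3 M NaOH, 0 °C
Reagents that add atoms: water, O
Why: Markovnikov oxymercuration–demercuration; in the chair that places the angular methyl axial (the local arrangement of labd-8(17)-enes) axial entry of water at C2 is blocked by that methyl, so water should enter equatorially, anti to the C1 side chain, giving the 2R carbinol.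

Step 11
Reactants: 19 methyl (3S)-5-[(1R,2R,4aR,8aS)-2-hydroxy-2,5,5,8a-tetramethyldecahydronaphthalen-1-yl]-3-methylpentanoate
Product: 20 methyl (3S)-5-[(1R,2R,4aR,8aS)-2-acetoxy-2,5,5,8a-tetramethyldecahydronaphthalen-1-yl]-3-methylpentanoate
Conditions: Ac2O, DMAP, Et3N, CH2Cl2, 40 °C
Reagents that add atoms: acetic anhydride, CC(=O)OC(C)=O
Why: DMAP-catalysed acylation of a hindered tertiary alcohol with retention at carbon; nothing else in the molecule is acylable.

Step 12
Reactants: 20 methyl (3S)-5-[(1R,2R,4aR,8aS)-2-acetoxy-2,5,5,8a-tetramethyldecahydronaphthalen-1-yl]-3-methylpentanoate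
Product: 21 (3S)-5-[(1R,2R,4aR,8aS)-2-acetoxy-2,5,5,8a-tetramethyldecahydronaphthalen-1-yl]-3-methylpentanoic acid
Conditions: LiOH·H2O (1.5 equiv), THF/MeOH/H2O, 0 °C→rt; then 1 M HCl
Reagents that add atoms: lithium hydroxide, [Li+].[OH-]
Why: Saponification of the unhindered primary-chain methyl ester should be much faster than that of the tertiary acetate, which is flanked by two fully substituted carbons.

Compound list
1 | 3-methylcyclohex-2-en-1-one | CC1=CC(=O)CCC1 | starting material
2 | 5-bromo-2-methylpent-2-ene | CC(C)=CCCBr | starting material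
3 | (4-methylpent-3-en-1-yl)magnesium bromide | CC(C)=CCC[Mg]Br | intermediate
4 | (R)-3-methyl-3-(4-methylpent-3-en-1-yl)cyclohexan-1-one | O=C1CCC[C@](C)(CCC=C(C)C)C1 | intermediate
5 | (S)-5-methyl-5-(4-methylpent-3-en-1-yl)cyclohex-2-en-1-one | O=C1C=CC[C@](C)(CCC=C(C)C)C1 | intermediate
6 | (S)-5-(4-chloro-4-methylpentyl)-5-methylcyclohex-2-en-1-one | O=C1C=CC[C@](C)(CCCC(C)(C)Cl)C1 | intermediate
7 | (R)-tert-butyl{[5-(4-chloro-4-methylpentyl)-5-methylcyclohexa-1,3-dien-1-yl]oxy}dimethylsilane | CC(C)(C)[Si](C)(C)OC1=CC=C[C@](C)(CCCC(C)(C)Cl)C1 | intermediate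
8 | (4aR,8aR)-5,5,8a-trimethyl-4a,5,6,7,8,8a-hexahydronaphthalen-2(1H)-one (cis-fused) | O=C1C=C[C@@H]2C(C)(C)CCC[C@]2(C)C1 | intermediate
9 | (R)-5-methoxy-3-methyl-5-oxopentanoic acid ((R)-methyl hydrogen 3-methylglutarate) | OC(=O)C[C@@H](C)CC(=O)OC | starting material
10 | (S)-5-hydroxy-3-methylpentanoic acid | OC(=O)C[C@@H](C)CCO | intermediate
11 | (S)-4-methyltetrahydro-2H-pyran-2-one | O=C1C[C@@H](C)CCO1 | intermediate
12 | trimethylsilyl (R)-5-iodo-3-methylpentanoate | C[Si](C)(C)OC(=O)C[C@@H](C)CCI | intermediate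
13 | methyl (R)-5-iodo-3-methylpentanoate | COC(=O)C[C@@H](C)CCI | intermediate
14 | lithium (4aR,8aS)-5,5,8a-trimethyl-4a,5,6,7,8,8a-hexahydronaphthalen-2-olate | [Li]OC1C=C[C@@H]2C(C)(C)CCC[C@]2(C)C=1 | intermediate
15 | methyl (3S)-3-methyl-5-[(1R,4aR,8aS)-5,5,8a-trimethyl-2-oxo-1,2,4a,5,6,7,8,8a-octahydronaphthalen-1-yl]pentanoate | O=C1C=C[C@@H]2C(C)(C)CCC[C@]2(C)[C@H]1CC[C@H](C)CC(=O)OC | intermediate
16 | methyl (3S)-3-methyl-5-[(1R,4aR,8aS)-5,5,8a-trimethyl-2-oxodecahydronaphthalen-1-yl]pentanoate | O=C1CC[C@@H]2C(C)(C)CCC[C@]2(C)[C@H]1CC[C@H](C)CC(=O)OC | intermediate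
17 | methyl (3S)-3-methyl-5-[(1S,4aR,8aS)-5,5,8a-trimethyl-2-methylidenedecahydronaphthalen-1-yl]pentanoate | C=C1CC[C@@H]2C(C)(C)CCC[C@]2(C)[C@H]1CC[C@H](C)CC(=O)OC | intermediate
18 | methyl (3S)-5-[(1R,2R,4aR,8aS)-2-[(acetoxymercurio)methyl]-2-hydroxy-5,5,8a-trimethyldecahydronaphthalen-1-yl]-3-methylpentanoate | CC(=O)O[Hg]C[C@@]1(O)CC[C@@H]2C(C)(C)CCC[C@]2(C)[C@H]1CC[C@H](C)CC(=O)OC | intermediate
19 | methyl (3S)-5-[(1R,2R,4aR,8aS)-2-hydroxy-2,5,5,8a-tetramethyldecahydronaphthalen-1-yl]-3-methylpentanoate | O[C@]1(C)CC[C@@H]2C(C)(C)CCC[C@]2(C)[C@H]1CC[C@H](C)CC(=O)OC | intermediate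
20 | methyl (3S)-5-[(1R,2R,4aR,8aS)-2-acetoxy-2,5,5,8a-tetramethyldecahydronaphthalen-1-yl]-3-methylpentanoate | CC(=O)O[C@]1(C)CC[C@@H]2C(C)(C)CCC[C@]2(C)[C@H]1CC[C@H](C)CC(=O)OC | intermediate
21 | (3S)-5-[(1R,2R,4aR,8aS)-2-acetoxy-2,5,5,8a-tetramethyldecahydronaphthalen-1-yl]-3-methylpentanoic acid | CC(=O)O[C@]1(C)CC[C@@H]2C(C)(C)CCC[C@]2(C)[C@H]1CC[C@H](C)CC(=O)O | target

Total step count: 12. Longest linear sequence: 10 (steps 1–4 and 7–12).

Steps most likely to fail

Step 4. The silylation may give the cross-conjugated rather than the linear dienol ether, so that the ring closes at the wrong α′-carbon, or the tertiary chloride may lose HCl instead of being captured. The fallback closes the ring at a simple enol and then transposes the carbonyl. It sets out from 1 and 3, using the enantiomeric catalyst in the step 1 procedure to give (S)-3-methyl-3-(4-methylpent-3-en-1-yl)cyclohexan-1-one F1. Triflic acid in CH2Cl2 at −78 °C should cyclise it through its C2 enol, the only enol carbon that can reach the tertiary cation through a six-membered transition state, to cis-(4aR,8aR)-4a,8,8-trimethyloctahydronaphthalen-1(2H)-one F2. IBX can desaturate only the open side and gives the enone (4aR,8aR)-4a,8,8-trimethyl-4a,5,6,7,8,8a-hexahydronaphthalen-1(4H)-one F3. Alkaline hydrogen peroxide gives the epoxy ketone 2,3-epoxy-4a,8,8-trimethyloctahydronaphthalen-1(2H)-one F4. Wharton transposition with hydrazine hydrate and acetic acid gives the allylic alcohol (4aR,8aR)-5,5,8a-trimethyl-1,2,4a,5,6,7,8,8a-octahydronaphthalen-2-ol F5, and MnO2 oxidation rejoins the route at 8.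

Step 7. C-alkylation of the hindered dienolate by an unactivated iodide may be slow, letting proton transfer and O-alkylation compete. The fallback forms the same bond by an aldol reaction and then removes the extra oxygen. It sets out from 13, which Kornblum oxidation (DMSO, NaHCO3, heat) converts into methyl (S)-3-methyl-5-oxopentanoate F6. Dienolate 14, made from 8 as in step 7, should add to F6 at −78 °C on the same convex face to give the aldol adduct methyl (3S)-5-hydroxy-3-methyl-5-[(1S,4aR,8aS)-5,5,8a-trimethyl-2-oxo-1,2,4a,5,6,7,8,8a-octahydronaphthalen-1-yl]pentanoate F7, as a mixture at the carbinol carbon. 1,1′-Thiocarbonyldiimidazole gives the imidazolyl thiocarbonate of the aldol adduct F8, and Bu3SnH/AIBN (Barton–McCombie) removes the oxygen to rejoin the route at 15.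

Step 10. Water capture at the ring carbon may show poor facial selectivity if the other chair of the flexible cis-decalin reacts. The fallback fixes the configuration in a peracid epoxidation instead. It sets out from 17: m-CPBA should approach equatorially, anti to the side chain, to give the spiro-epoxide methyl (3S)-3-methyl-5-[(1R,2R,4aR,8aS)-5,5,8a-trimethyldecahydrospiro[naphthalene-2,2′-oxiran]-1-yl]pentanoate F9. LiI/AcOH opens it at the CH2 to the iodohydrin methyl (3S)-5-[(1R,2R,4aR,8aS)-2-hydroxy-2-(iodomethyl)-5,5,8a-trimethyldecahydronaphthalen-1-yl]-3-methylpentanoate F10, and Bu3SnH/AIBN reduces the C–I bond to rejoin the route at 19.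

Further compounds
F1 | step 4 | (S)-3-methyl-3-(4-methylpent-3-en-1-yl)cyclohexan-1-one | O=C1CCC[C@@](C)(CCC=C(C)C)C1
F2 | step 4 | cis-(4aR,8aR)-4a,8,8-trimethyloctahydronaphthalen-1(2H)-one | O=C1CCC[C@@]2(C)CCCC(C)(C)[C@@H]12
F3 | step 4 | (4aR,8aR)-4a,8,8-trimethyl-4a,5,6,7,8,8a-hexahydronaphthalen-1(4H)-one | O=C1C=CC[C@@]2(C)CCCC(C)(C)[C@@H]12
F4 | step 4 | 2,3-epoxy-4a,8,8-trimethyloctahydronaphthalen-1(2H)-one (epoxide configuration not fixed) | O=C1C2OC2C[C@@]3(C)CCCC(C)(C)[C@@H]13
F5 | step 4 | (4aR,8aR)-5,5,8a-trimethyl-1,2,4a,5,6,7,8,8a-octahydronaphthalen-2-ol (carbinol configuration not fixed) | OC1C=C[C@@H]2C(C)(C)CCC[C@]2(C)C1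
F6 | step 7 | methyl (S)-3-methyl-5-oxopentanoate | COC(=O)C[C@@H](C)CC=O
F7 | step 7 | methyl (3S)-5-hydroxy-3-methyl-5-[(1S,4aR,8aS)-5,5,8a-trimethyl-2-oxo-1,2,4a,5,6,7,8,8a-octahydronaphthalen-1-yl]pentanoate | O=C1C=C[C@@H]2C(C)(C)CCC[C@]2(C)[C@H]1C(O)C[C@H](C)CC(=O)OC
F8 | step 7 | imidazolyl thiocarbonate of the aldol adduct | O=C1C=C[C@@H]2C(C)(C)CCC[C@]2(C)[C@H]1C(OC(=S)n1ccnc1)C[C@H](C)CC(=O)OC
F9 | step 10 | methyl (3S)-3-methyl-5-[(1R,2R,4aR,8aS)-5,5,8a-trimethyldecahydrospiro[naphthalene-2,2′-oxiran]-1-yl]pentanoate | O1C[C@]12CC[C@@H]3C(C)(C)CCC[C@]3(C)[C@H]2CC[C@H](C)CC(=O)OC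
F10 | step 10 | methyl (3S)-5-[(1R,2R,4aR,8aS)-2-hydroxy-2-(iodomethyl)-5,5,8a-trimethyldecahydronaphthalen-1-yl]-3-methylpentanoate | IC[C@@]1(O)CC[C@@H]2C(C)(C)CCC[C@]2(C)[C@H]1CC[C@H](C)CC(=O)OC
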